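I take a small charge, 20 mM of D with 8.3 mol% of Q, and ask what the fraction of D left has to be for Saturday's closed flask to lose first place, reckoning with the fraction left and not the fraction made.

| flask | D | Q | remark | time |
|---|---|---|---|---|
| noon | 20 mM | 8.3 mol% | run made earlier |  |
| autumn | 20 mM | 12 mol% | run made earlier |  |
| dusk | 20 mM | 18 mol% | run made earlier |  |
| Tuesday's | 20 mM | 8.3 mol% | one stirred flow tank at steady state, fed with the mixture as stated, mean residence time 12 h |  |
| Saturday's | 20 mM | 8.3 mol% | everything together in a closed stirred flask, run for 12 h | 12 h |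
| Monday's | 20 mM (fed, over 12.0 h) | 8.3 mol% | all but D at the start; D goes in evenly over 12.0 h, the run ends at 12 h | 12 h |

| run | time / h | Z / % | D / % |
|---|---|---|---|
| noon | 1.00 | 12.8 | 86.9 |
| noon | 2.00 | 21.7 | 78.5 |
| noon | 5.00 | 38.2 | 59.4 |
| noon | 12.0 | 54.6 | 40.2 |
| autumn | 4.00 | 44.2 | 54.7 |
| autumn | 8.00 | 57.3 | 37.2 |
| autumn | 10.0 | 60.7 | 31.0 |
| autumn | 15.0 | 63.8 | 26.5 |
| dusk | 4.00 | 55.0 | 41.4 |
| dusk | 8.00 | 65.4 | 23.7 |
| dusk | 10.0 | 67.2 | 20.7 |
| dusk | 15.0 | 68.4 | 16.8 |

(standard deviation of a reading: 0.5 percentage points)

- the stated concentrations are those of everything mixed, before any reaction; amounts are the same in each set-up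
- the feed brings no volume worth counting
- the earlier runs were made in a closed, stirred flask

* the set-up with the highest amount of Z at the outlet or at the end, in percent of the D put in ("none" if the first two lie within 2 percentage points) (Tuesday's / Saturday's / Monday's / none)
* amount of Z at the outlet or at the end, in percent of the D put in, Tuesday's
* amount of Z at the outlet or at the end, in percent of the D put in, Saturday's
* amount of Z at the outlet or at the end, in percent of the D put in, Monday's

Saturday's repeats the noon recipe for the noon time, so I take its Z as the noon reading, 54.6%, with D left at 40.2%; that makes 0.911 of what I call exposure, the natural logarithm of one over the fraction of D left. At one steady constant (pseudo-first-order), that exposure leaves 52.3% in Tuesday's tank, one over one plus the exposure, and 65.6% under Monday's even feed, one minus the closed flask's fraction left, over the exposure. For the opposite outcome at that steady constant, Tuesday's tank, which leaves less D than Monday's feed, has to leave what the closed flask leaves, which takes a tank exposure, the constant times the residence time, of 1.49, or 1.64 times the closed flask's noon value. The constant is rough, though, because the noon run gains 0.140 in its first 1.00 h, faster than the 0.390 of its last 7.00 h. At noon's end 91.3% of the D consumed stands as Z, so I commit to 43.5% for Tuesday's and 31.4% for Monday's, both less than Saturday's 54.6%.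

The forecast, lower than my reckoning for Tuesday's and for Monday's, gives 36.5%, 54.6% and 27.5% for Tuesday's, Saturday's and Monday's, and closes with “The batch flask is clearly best.” The flask gives 37.7%, 54.8% and 36.9%, with Saturday's first.

    D + Q → E + Z (k = 111 L mol⁻¹ h⁻¹)
    D + E → Z + E, rate k2*[E]*[D] (k = 62.7 L mol⁻¹ h⁻¹)
    E + Z → J (k = 11.3 L mol⁻¹ h⁻¹)

In Saturday's at 12.0 h, D has a half-life of 18 h by the step from D to Z, an exposure rate of 0.0375 h⁻¹, less than the mean of 0.0759 h⁻¹ read from the noon run. There Z is still made 4.04 times faster than it is used up. For the neighbour on Saturday's recipe with 3.3 mol% of Q, scaling exposure with loading gives 0.362, so D left 69.6% and Z 27.8%. The computed flask holds D 65.2% and Z 33.4%.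

All runs come from a simulation on assumed constants.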